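The isoflavone is cut at ring C around O1 into a ring B enamine, a ring A acid chloride and water. The design rests on ring A: C8a, which carries O1, and C7, which carries the prenyl ether, are the ortho and para carbons relative to the C4 ketone, so both oxygens can enter by fluoride displacement from a 2,4-difluorobenzoyl unit. A single operation C-acylates the morpholine enamine of (3-benzyloxy-4-methoxyphenyl)acetaldehyde with 2,4-difluorobenzoyl chloride (C3–C4), swaps nitrogen for oxygen at C2 by hydrolysis, and lets the enolate oxygen expel the ortho fluorine to close ring C. Hydrogenolysis and prenoxide displacement of the para fluorine then complete the target.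

Key step: step 4

Assumption: O-benzylisovanillin 1 is bought with the benzyl ether in place. The benzyl group is kept as the 3'-O protecting group because it tolerates ylide, dilute acid, amine, acid chloride and hot carbonate. It is removed before the prenyl ether is made, since hydrogenolysis would not spare an O-prenyl group.

Step 1
Reactants: 1 3-(benzyloxy)-4-methoxybenzaldehyde (O-benzylisovanillin); 2 (methoxymethyl)triphenylphosphonium chloride
Product: 3 2-(benzyloxy)-1-methoxy-4-(2-methoxyethenyl)benzene (E/Z mixture)
Conditions: 2, KOtBu, THF, 0 °C; then 1, 0 °C to rt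
Reagents that add atoms: (methoxymethyl)triphenylphosphonium chloride, COC[P+](c1ccccc1)(c1ccccc1)c1ccccc1.[Cl-]
Why: Wittig olefination of a non-enolisable aromatic aldehyde with the ylide Ph3P=CHOMe, made in the flask with KOtBu, should give the methyl enol ether as an E/Z mixture that needs no separation because both isomers hydrolyse to the same aldehyde in step 2; the benzyl and methyl ethers are inert to the ylide.

Step 2
Reactants: 3 2-(benzyloxy)-1-methoxy-4-(2-methoxyethenyl)benzene; 4 water
Product: 5 2-[3-(benzyloxy)-4-methoxyphenyl]acetaldehyde
Conditions: 2 M aq HCl, THF, 50 °C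
Reagents that add atoms: water, O
Why: Acid-catalysed enol ether hydrolysis (protonation at the benzylic carbon, hydration of the oxocarbenium ion, loss of methanol) should unmask the homologated aldehyde while the aryl benzyl and methyl ethers stay untouched; the sensitive arylacetaldehyde is extracted and carried into step 3 at once without purification.

Step 3
Reactants: 5 2-[3-(benzyloxy)-4-methoxyphenyl]acetaldehyde; 6 morpholine
Product: 7 4-{(E)-2-[3-(benzyloxy)-4-methoxyphenyl]ethenyl}morpholine
Conditions: morpholine, 4 Å MS, toluene, rt
Reagents that add atoms: morpholine, C1COCCN1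
Why: Condensation of an aldehyde with a secondary amine under dehydrating conditions (enamine formation) is especially easy here because the new C=C bond is conjugated with ring B, and the E isomer is expected since it keeps the morpholine ring away from the aryl group.

Step 4
Reactants: 7 4-{(E)-2-[3-(benzyloxy)-4-methoxyphenyl]ethenyl}morpholine; 8 2,4-difluorobenzoyl chloride; 4 water
Product: 11 3-[3-(benzyloxy)-4-methoxyphenyl]-7-fluoro-4H-chromen-4-one, via morpholino enaminone 9 (not isolated), via hydroxymethylene ketone 10 (not isolated)
Conditions: 8, Et3N, MeCN, 0 °C to rt; then aq K2CO3, 70 °C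
Reagents that add atoms: 2,4-difluorobenzoyl chloride, O=C(Cl)c1ccc(F)cc1F; water, O
Why: The β-carbon of enamine 7, the carbon that already bears ring B, attacks acid chloride 8 in a Stork-type enamine C-acylation and Et3N removes the acidified proton, giving vinylogous amide 9 with C3–C4 in place (the carbonate later frees Et3N from its hydrochloride). Hydroxide from the aqueous carbonate then adds to the aminomethylene carbon and morpholine is expelled (addition–elimination at a vinylogous amide), which puts O1 on C2 and leaves the chelated Z enolate of 10. Ring C closes by intramolecular nucleophilic aromatic substitution: the enolate oxygen adds to the fluorine-bearing carbon ortho to the ketone (future C8a) to form a six-membered ring, the charge of the Meisenheimer adduct is taken up by the C4 carbonyl, and fluoride leaves. The closest known reaction types are the acylation of enamines with aroyl chlorides and the carbonate-mediated cyclisation of 2-fluoroaroyl 1,3-dicarbonyl enolates to chromones and 4-quinolones. No stereocentre is formed, and the alkene geometry of 7 and 9 is of no consequence because the enolate of 10 equilibrates to the Z form needed for closure. The step needs ortho over para fluoride displacement, which the substrate secures because only the ortho carbon lies within reach of the tethered oxygen in a six-membered transition state, so the para fluorine survives as the handle for step 6.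

Step 5
Reactants: 11 3-[3-(benzyloxy)-4-methoxyphenyl]-7-fluoro-4H-chromen-4-one
Product: 12 7-fluoro-3-(3-hydroxy-4-methoxyphenyl)-4H-chromen-4-one
Conditions: H2 (1 atm), 10% Pd/C, EtOAc–MeOH, rt
Reagents that add atoms: none
Why: Hydrogenolysis of a benzyl aryl ether over Pd/C is much faster at one atmosphere and room temperature than reduction of the C2–C3 double bond of the vinylogous ester or cleavage of the aryl C–F bond, so stopping after uptake of one equivalent of H2 should give the phenol cleanly.

Step 6
Reactants: 12 7-fluoro-3-(3-hydroxy-4-methoxyphenyl)-4H-chromen-4-one; 13 prenol (3-methylbut-2-en-1-ol)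
Product: 14 7-prenyloxy-3'-hydroxy-4'-methoxyisoflavone, 3-(3-hydroxy-4-methoxyphenyl)-7-[(3-methylbut-2-en-1-yl)oxy]-4H-chromen-4-one
Conditions: prenol (3.5 equiv), NaH (3 equiv), THF, 0 °C; then 12, DMF, 0 °C to rt; then dilute aq HCl to pH 5
Reagents that add atoms: prenol, CC(C)=CCO
Why: Nucleophilic aromatic substitution by addition–elimination: prenoxide adds at C7, para to the C4 carbonyl that carries the charge of the Meisenheimer intermediate, and fluoride leaves, while the 3'-phenoxide formed by the first equivalent of alkoxide is a much weaker nucleophile and, sitting meta to C1', does not feed electron density into ring A; alkoxide addition at C2 is reversible, and mild acidification returns the free phenol without harming the prenyl ether.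

Compound list
1 | 3-(benzyloxy)-4-methoxybenzaldehyde (O-benzylisovanillin) | COc1ccc(C=O)cc1OCc1ccccc1 | starting material
2 | (methoxymethyl)triphenylphosphonium chloride | COC[P+](c1ccccc1)(c1ccccc1)c1ccccc1.[Cl-] | starting material
3 | 2-(benzyloxy)-1-methoxy-4-(2-methoxyethenyl)benzene, E/Z mixture (geometry not specified) | COC=Cc1ccc(OC)c(OCc2ccccc2)c1 | intermediate
4 | water | O | starting material
5 | 2-[3-(benzyloxy)-4-methoxyphenyl]acetaldehyde | COc1ccc(CC=O)cc1OCc1ccccc1 | intermediate
6 | morpholine | C1COCCN1 | starting material
7 | 4-{(E)-2-[3-(benzyloxy)-4-methoxyphenyl]ethenyl}morpholine | COc1ccc(/C=C/N2CCOCC2)cc1OCc1ccccc1 | intermediate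
8 | 2,4-difluorobenzoyl chloride | O=C(Cl)c1ccc(F)cc1F | starting material
9 | (2E)-2-[3-(benzyloxy)-4-methoxyphenyl]-1-(2,4-difluorophenyl)-3-(morpholin-4-yl)prop-2-en-1-one (not isolated; geometry labile, E expected) | COc1ccc(cc1OCc1ccccc1)/C(=C\N1CCOCC1)C(=O)c1ccc(F)cc1F | intermediate
10 | (2Z)-2-[3-(benzyloxy)-4-methoxyphenyl]-1-(2,4-difluorophenyl)-3-hydroxyprop-2-en-1-one (not isolated; present as its potassium enolate) | COc1ccc(cc1OCc1ccccc1)/C(=C/O)C(=O)c1ccc(F)cc1F | intermediate
11 | 3-[3-(benzyloxy)-4-methoxyphenyl]-7-fluoro-4H-chromen-4-one | COc1ccc(cc1OCc1ccccc1)-c1coc2cc(F)ccc2c1=O | intermediate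
12 | 7-fluoro-3-(3-hydroxy-4-methoxyphenyl)-4H-chromen-4-one | COc1ccc(cc1O)-c1coc2cc(F)ccc2c1=O | intermediate
13 | prenol (3-methylbut-2-en-1-ol) | CC(C)=CCO | starting material
14 | 7-prenyloxy-3'-hydroxy-4'-methoxyisoflavone, 3-(3-hydroxy-4-methoxyphenyl)-7-[(3-methylbut-2-en-1-yl)oxy]-4H-chromen-4-one (no stereocentres) | COc1ccc(-c2coc3cc(OCC=C(C)C)ccc3c2=O)cc1O | target

Total step count: 6. Longest linear sequence: 6 steps (1 to 14).

Steps most likely to fail

Step 4 (key step). Three processes could divert it:
- exchange of morpholine for oxygen at C2 may be slow under carbonate;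
- the released morpholine may attack the para fluorine;
- hydroxide may cleave the formyl carbon from the enolate of 10 (retro-Claisen deformylation) before the ring closes.

The fallback is the chalcone oxidative rearrangement route to isoflavones. It sets out from 1 and comes back at 11, so steps 1 to 3 would be dropped. Claisen–Schmidt condensation of 1 with purchased 1-(4-fluoro-2-hydroxyphenyl)ethan-1-one (CC(=O)c1ccc(F)cc1O) under KOH in EtOH at rt should give the chalcone (2E)-3-[3-(benzyloxy)-4-methoxyphenyl]-1-(4-fluoro-2-hydroxyphenyl)prop-2-en-1-one F1. Oxidative 1,2-shift of the electron-rich ring B aryl group with Tl(NO3)3·3H2O in MeOH–HC(OMe)3 should give the acetal 2-[3-(benzyloxy)-4-methoxyphenyl]-1-(4-fluoro-2-hydroxyphenyl)-3,3-dimethoxypropan-1-one F2. Warming F2 with HCl in MeOH should close ring C through the phenol oxygen, with loss of two molecules of methanol, to give 11.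

Step 6. Three processes could divert it:
- alkoxide addition at C2 may open ring C and lead on to loss of C2 as formate;
- the sodium phenoxide of 12 may be poorly soluble, so the displacement stalls;
- the 3'-phenoxide may compete as a nucleophile and give diaryl ethers.

The fallback reverses the polarity of the prenyl transfer. It sets out from 12 and comes back at 14. Heating 12 with (E)-benzaldehyde oxime and K2CO3 in DMSO (oximate as a hydroxide surrogate, no strong alkoxide present) should give the O-aryl oxime 7-{[(E)-benzylideneamino]oxy}-3-(3-hydroxy-4-methoxyphenyl)-4H-chromen-4-one F3. F3 would not be isolated: under the same basic conditions it should lose benzonitrile and leave calycosin, 7-hydroxy-3-(3-hydroxy-4-methoxyphenyl)-4H-chromen-4-one F4. Alkylation of F4 with one equivalent each of prenyl bromide (CC(C)=CCBr) and K2CO3 in acetone at rt should then take place at the 7-OH to give 14, since this vinylogous acid, conjugated with the C4 carbonyl, is clearly more acidic than the 3'-OH.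

Step 2. The electron-rich arylacetaldehyde 5 may undergo self-aldol condensation and air oxidation during the acidic hydrolysis and the concentration, so that little of it reaches step 3.

The fallback is a Horner–Wittig enamine synthesis that never liberates the aldehyde. It sets out from 1 (and 6) and comes back at 7. Morpholine 6, paraformaldehyde and diphenylphosphine oxide, Ph2P(O)H, should condense (phospha-Mannich reaction, toluene, 80 °C) to diphenyl(morpholin-4-ylmethyl)phosphine oxide F5. Lithiation of F5 (n-BuLi, THF, −78 °C) and addition to aldehyde 1 should give the β-hydroxy phosphine oxide 1-[3-(benzyloxy)-4-methoxyphenyl]-2-(diphenylphosphoryl)-2-(morpholin-4-yl)ethan-1-ol F6. KOtBu in THF should then trigger syn elimination of diphenylphosphinate and deliver enamine 7. Any Z isomer formed is of no consequence, because the alkene geometry is lost in step 4.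

Further compounds
F1 | step 4 | (2E)-3-[3-(benzyloxy)-4-methoxyphenyl]-1-(4-fluoro-2-hydroxyphenyl)prop-2-en-1-one | COc1ccc(/C=C/C(=O)c2ccc(F)cc2O)cc1OCc1ccccc1
F2 | step 4 | 2-[3-(benzyloxy)-4-methoxyphenyl]-1-(4-fluoro-2-hydroxyphenyl)-3,3-dimethoxypropan-1-one (racemic) | COc1ccc(cc1OCc1ccccc1)C(C(OC)OC)C(=O)c1ccc(F)cc1O
F3 | step 6 | 7-{[(E)-benzylideneamino]oxy}-3-(3-hydroxy-4-methoxyphenyl)-4H-chromen-4-one | COc1ccc(cc1O)-c1coc2cc(O/N=C/c3ccccc3)ccc2c1=O
F4 | step 6 | calycosin, 7-hydroxy-3-(3-hydroxy-4-methoxyphenyl)-4H-chromen-4-one | COc1ccc(cc1O)-c1coc2cc(O)ccc2c1=O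
F5 | step 2 | diphenyl(morpholin-4-ylmethyl)phosphine oxide | O=P(CN1CCOCC1)(c1ccccc1)c1ccccc1
F6 | step 2 | 1-[3-(benzyloxy)-4-methoxyphenyl]-2-(diphenylphosphoryl)-2-(morpholin-4-yl)ethan-1-ol (mixture of racemic diastereomers) | COc1ccc(cc1OCc1ccccc1)C(O)C(N1CCOCC1)P(=O)(c1ccccc1)c1ccccc1
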